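Ring B (C6–C11, the cyclohexene) is cut out of a cyclohept-4-enone. The feature used is the array C11(H)(iPr)–C6(spiro)–C1(=O): a ring B carbon that bears a ring A carbonyl next to the stereocentre, which is the product pattern of a Wolff rearrangement. In the key step a 2-diazocycloheptenone loses N2 and C11 shifts from C1 to C6 with retention (seven- to six-membered ring). The expelled C1 ketene is taken up by the enolate of a keto ester holding C2–C5. The C6 enolate so formed closes ring A by Dieckmann acylation anti to the isopropyl group. One operation gives ring B, ring A and the spiro centre. The precursor is monocyclic and made by metathesis.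

Key step: step 7

Remark: atoms are numbered as in the name of 19 (ring A = C1–C6, ring B = C6–C11, C6 = spiro carbon), and 1, 5 and 12 are taken to be catalogue compounds.

Step 1
Reactants: 1 (4S)-4-benzyl-3-(3-methylbutanoyl)-1,3-oxazolidin-2-one
Product: 2 (4S)-4-benzyl-3-[(2S)-2-(propan-2-yl)pent-4-enoyl]-1,3-oxazolidin-2-one
Conditions: NaN(SiMe3)2, THF, −78 °C; allyl iodide, −78 → −40 °C
Reagents that add atoms: allyl iodide, C=CCI
Why: Evans asymmetric alkylation: the chelated Z sodium enolate is shielded on one face by the benzyl group, so allyl iodide enters from the other face and sets the (S) centre that becomes C11.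

Step 2
Reactants: 2 (4S)-4-benzyl-3-[(2S)-2-(propan-2-yl)pent-4-enoyl]-1,3-oxazolidin-2-one
Product: 4 (2S)-2-(propan-2-yl)pent-4-enoic acid, via peroxy acid 3 (not isolated)
Conditions: LiOH, H2O2, THF/H2O, 0 °C; aq. Na2SO3; then HCl
Reagents that add atoms: hydrogen peroxide, OO (one O stays as the acid OH)
Why: Hydroperoxide attacks the exocyclic imide carbonyl selectively even next to a branched centre (standard auxiliary cleavage), sulfite reduces the peroxy acid, and the weakly basic medium leaves the α-centre untouched.

Step 3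
Reactants: 4 (2S)-2-(propan-2-yl)pent-4-enoic acid; 5 myrcene
Product: 8 (4S)-12-methyl-8-methylidene-4-(propan-2-yl)trideca-1,11-dien-5-one, via acid chloride 6 (not isolated), via alkylzirconocene 7 (not isolated)
Conditions: 4, (COCl)2, cat. DMF, CH2Cl2, 0 °C → rt, evaporate; separately 5, Cp2Zr(H)Cl, THF, rt; combine, CuBr·SMe2 (10 mol %), THF, rt
Reagents that add atoms: oxalyl chloride, O=C(Cl)C(Cl)=O (Cl of 6 only); Cp2Zr(H)Cl, [H-].[Cl-].[Zr+4].c1cc[cH-]c1.c1cc[cH-]c1 (Zr fragment of 7 only, only its H stays in 8)
Why: Hydrozirconation of a 1,3-diene adds Zr–H across the less hindered monosubstituted double bond with Zr on the terminal carbon and leaves the other two alkenes alone, and the copper-catalysed acylation of the alkylzirconocene by the acid chloride stops at the ketone without base, so the α-centre is not epimerised.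

Step 4
Reactants: 8 (4S)-12-methyl-8-methylidene-4-(propan-2-yl)trideca-1,11-dien-5-one
Product: 9 (2S)-5-(4-methylpent-3-en-1-yl)-2-(propan-2-yl)cyclohept-4-en-1-one
Conditions: second-generation Grubbs catalyst (H2IMes)(PCy3)Cl2Ru=CHPh (5 mol %), CH2Cl2 (0.005 M), reflux
Reagents that add atoms: none
Why: Ring-closing metathesis joins the monosubstituted and the 1,1-disubstituted terminal alkenes to the trisubstituted olefin of a seven-membered ring with loss of ethene, while the prenyl-type alkene is too hindered and wrongly spaced (it could only give a cyclobutene) to interfere.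

Step 5
Reactants: 9 (2S)-5-(4-methylpent-3-en-1-yl)-2-(propan-2-yl)cyclohept-4-en-1-one
Product: 11 (7S)-2-diazo-4-(4-methylpent-3-en-1-yl)-7-(propan-2-yl)cyclohept-4-en-1-one, via trifluoroacetyl ketone 10 (not isolated)
Conditions: LiN(SiMe3)2, THF, −78 °C; CF3CO2CH2CF3; aq. HCl work-up; then MsN3, Et3N, H2O, MeCN, rt
Reagents that add atoms: methanesulfonyl azide, CS(=O)(=O)N=[N+]=[N-]; 2,2,2-trifluoroethyl trifluoroacetate, O=C(OCC(F)(F)F)C(F)(F)F (its CF3CO group stays only in 10)
Why: Detrifluoroacetylative Regitz diazo transfer: the hindered amide base deprotonates kinetically at the open α-methylene and not at the tertiary C–H beside the isopropyl group, so activation and diazo transfer occur only there and the stereocentre is untouched.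

Step 6
Reactants: 12 methyl 2-methyl-3-oxopentanoate
Product: 13 methyl 2,2-dimethyl-3-oxopentanoate
Conditions: MeI, K2CO3, acetone, reflux
Reagents that add atoms: iodomethane, CI
Why: C-alkylation of the β-keto ester enolate builds the quaternary carbon that becomes C4 and leaves the CH2 of the ethyl ketone (future C2) as the only acidic position.

Step 7
Reactants: 11 (7S)-2-diazo-4-(4-methylpent-3-en-1-yl)-7-(propan-2-yl)cyclohept-4-en-1-one; 13 methyl 2,2-dimethyl-3-oxopentanoate
Product: 18 (6R,11S)-3-hydroxy-2,4,4-trimethyl-8-(4-methylpent-3-en-1-yl)-11-(propan-2-yl)spiro[5.5]undeca-2,8-diene-1,5-dione, via ketene 14 (not isolated), via lithium enolate 15 (not isolated), via keto enolate 16 (not isolated), via dienediolate 17 (not isolated)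
Conditions: 11, hν (365 nm LED), THF, −78 °C; cannulate into 15 [13, LiN(iPr)2 (1.05 equiv), THF, −78 °C]; after 15 min LiN(iPr)2 (1.2 equiv), −78 → 0 °C; 1 M HCl
Reagents that add atoms: lithium diisopropylamide, [Li+].CC(C)[N-]C(C)C (Li of 15, 16 and 17 only)
Why: Direct photolysis of the cyclic, s-Z-locked diazo ketone expels N2 while C11 migrates from the carbonyl carbon (C1) to the diazo carbon (C6) in a concerted Wolff rearrangement, which contracts the cycloheptene to ring B by a 1,2-shift and pushes C1 out of the ring as ketene 14. Lithium enolate 15 adds through carbon to C1 in the ketene plane from the side of the C7 methylene and gives the C6 enolate 16 regiospecifically; the second portion of base removes the acidic C2–H so that 16 is not quenched by proton transfer, and dienediolate 17 attacks the ester carbon C5 in a Dieckmann condensation that closes ring A in the 6-(enolendo)-exo-trig mode and is driven by loss of methoxide and formation of the stable trione enolate. The closest known reaction types are the photochemical Wolff ring contraction of 2-diazocycloalkanones, the C-acylation of lithium enolates by ketenes and the γ-acylation of 1,3-diketone dianions. C11 keeps its configuration because the migrating carbon moves with retention, and afterwards it is no longer next to a carbonyl group. The spiro centre C6 is controlled by C11: allylic 1,3-strain with the enolate oxygen turns the isopropyl group pseudoaxial, so C5 bonds to the opposite face and ends trans to isopropyl with C1 cis, which is the (6R,11S) series. The step needs rearrangement to win over the 1,2-hydride shift of a free carbene (secured by the s-Z geometry and by light instead of metal catalysis) and C- over O-acylation of 15 (secured by the lithium counter-ion in THF).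

Step 8
Reactants: 18 (6R,11S)-3-hydroxy-2,4,4-trimethyl-8-(4-methylpent-3-en-1-yl)-11-(propan-2-yl)spiro[5.5]undeca-2,8-diene-1,5-dione
Product: 19 (6R,11S)-3-methoxy-2,4,4-trimethyl-8-(4-methylpent-3-en-1-yl)-11-(propan-2-yl)spiro[5.5]undeca-2,8-diene-1,5-dione
Conditions: Me2SO4, K2CO3, acetone, rt
Reagents that add atoms: dimethyl sulfate, COS(=O)(=O)OC
Why: O-alkylation of the vinylogous acid with a hard methylating agent: of the two enolate oxygens the one on C3 lies beside the gem-dimethyl carbon C4 and is more open than the one on C1, which is flanked by the spiro centre and the isopropyl-bearing C11, and no stereocentre is touched.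

Compound list
1 | (4S)-4-benzyl-3-(3-methylbutanoyl)-1,3-oxazolidin-2-one | CC(C)CC(=O)N1[C@@H](Cc2ccccc2)COC1=O | starting material
2 | (4S)-4-benzyl-3-[(2S)-2-(propan-2-yl)pent-4-enoyl]-1,3-oxazolidin-2-one | C=CC[C@@H](C(C)C)C(=O)N1[C@@H](Cc2ccccc2)COC1=O | intermediate
3 | (2S)-2-(propan-2-yl)pent-4-eneperoxoic acid, present as its lithium salt (not isolated) | C=CC[C@@H](C(C)C)C(=O)OO | intermediate
4 | (2S)-2-(propan-2-yl)pent-4-enoic acid | C=CC[C@@H](C(C)C)C(=O)O | intermediate
5 | myrcene (7-methyl-3-methylideneocta-1,6-diene) | C=CC(=C)CCC=C(C)C | starting material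
6 | (2S)-2-(propan-2-yl)pent-4-enoyl chloride (not isolated) | C=CC[C@@H](C(C)C)C(=O)Cl | intermediate
7 | chloridobis(cyclopentadienyl)(7-methyl-3-methylideneoct-6-en-1-yl)zirconium (not isolated) | CC(C)=CCCC(=C)C[CH2-].[Cl-].[Zr+4].c1cc[cH-]c1.c1cc[cH-]c1 | intermediate
8 | (4S)-12-methyl-8-methylidene-4-(propan-2-yl)trideca-1,11-dien-5-one | C=CC[C@@H](C(C)C)C(=O)CCC(=C)CCC=C(C)C | intermediate
9 | (2S)-5-(4-methylpent-3-en-1-yl)-2-(propan-2-yl)cyclohept-4-en-1-one | O=C1CCC(CCC=C(C)C)=CC[C@H]1C(C)C | intermediate
10 | (2S)-5-(4-methylpent-3-en-1-yl)-2-(propan-2-yl)-7-(trifluoroacetyl)cyclohept-4-en-1-one (not isolated) | O=C1C(C(=O)C(F)(F)F)CC(CCC=C(C)C)=CC[C@H]1C(C)C | intermediate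
11 | (7S)-2-diazo-4-(4-methylpent-3-en-1-yl)-7-(propan-2-yl)cyclohept-4-en-1-one | O=C1C(=[N+]=[N-])CC(CCC=C(C)C)=CC[C@H]1C(C)C | intermediate
12 | methyl 2-methyl-3-oxopentanoate (racemic) | CCC(=O)C(C)C(=O)OC | starting material
13 | methyl 2,2-dimethyl-3-oxopentanoate | CCC(=O)C(C)(C)C(=O)OC | intermediate
14 | [(6S)-3-(4-methylpent-3-en-1-yl)-6-(propan-2-yl)cyclohex-3-en-1-ylidene]methanone, the ketene (not isolated) | O=C=C1CC(CCC=C(C)C)=CC[C@H]1C(C)C | intermediate
15 | lithium 5-methoxy-4,4-dimethyl-5-oxopent-2-en-3-olate, the enolate of 13 (not isolated) | [Li+].CC=C([O-])C(C)(C)C(=O)OC | intermediate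
16 | lithium 1-[(6S)-3-(4-methylpent-3-en-1-yl)-6-(propan-2-yl)cyclohex-3-en-1-ylidene]-5-methoxy-2,4,4-trimethyl-3,5-dioxopentan-1-olate (not isolated) | [Li+].COC(=O)C(C)(C)C(=O)C(C)C([O-])=C1CC(CCC=C(C)C)=CC[C@H]1C(C)C | intermediate
17 | dilithium dienediolate formed from 16 by loss of the C2 proton (not isolated) | [Li+].[Li+].COC(=O)C(C)(C)C([O-])=C(C)C([O-])=C1CC(CCC=C(C)C)=CC[C@H]1C(C)C | intermediate
18 | (6R,11S)-3-hydroxy-2,4,4-trimethyl-8-(4-methylpent-3-en-1-yl)-11-(propan-2-yl)spiro[5.5]undeca-2,8-diene-1,5-dione (spiro trione drawn as its enol) | OC1=C(C)C(=O)[C@]2(CC(CCC=C(C)C)=CC[C@H]2C(C)C)C(=O)C1(C)C | intermediate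
19 | (6R,11S)-3-methoxy-2,4,4-trimethyl-8-(4-methylpent-3-en-1-yl)-11-(propan-2-yl)spiro[5.5]undeca-2,8-diene-1,5-dione | COC1=C(C)C(=O)[C@]2(CC(CCC=C(C)C)=CC[C@H]2C(C)C)C(=O)C1(C)C | target

Total step count: 8. Longest linear sequence: 7 (steps 1, 2, 3, 4, 5, 7, 8).

Steps most likely to fail

Step 7. Three things may go wrong:
- Proton transfer between adduct molecules may quench the C6 enolate before it cyclises.
- The enolate may add to the ketene through oxygen.
- The facial selectivity of the ring closure may be poor.

The fallback sets out from 11 and comes back at 18. It keeps the ring contraction but builds the spiro centre in an intermolecular step. Irradiation of 11 in methanol gives methyl (6S)-3-(4-methylpent-3-en-1-yl)-6-(propan-2-yl)cyclohex-3-ene-1-carboxylate F1 by the classical Wolff ring contraction; the configuration at the ester carbon does not matter. LiN(iPr)2 turns it into the ester enolate. This enolate adds anti to the isopropyl group to 2,2-dimethyl-3-oxopentanal F2, which is made from the morpholine enamine of isobutyraldehyde and propanoyl chloride. The product is methyl (6S)-1-(1-hydroxy-2,2-dimethyl-3-oxopentyl)-3-(4-methylpent-3-en-1-yl)-6-(propan-2-yl)cyclohex-3-ene-1-carboxylate F3, with the ester cis to isopropyl. Dess–Martin oxidation gives methyl (6S)-1-(2,2-dimethyl-3-oxopentanoyl)-3-(4-methylpent-3-en-1-yl)-6-(propan-2-yl)cyclohex-3-ene-1-carboxylate F4. KOtBu in THF then closes ring A by Dieckmann condensation of the ethyl ketone enolate onto the ester, which gives 18.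

Step 8. Methylation may occur at the wrong enolate oxygen (the one on C1) or at carbon C2. The fallback sets out from 18 and comes back at 19. It replaces kinetic enolate alkylation by acid-catalysed addition–elimination. With HC(OMe)3, MeOH and catalytic camphorsulfonic acid at rt, the least hindered carbonyl C3 should be ketalised to (6R,11S)-3,3-dimethoxy-2,4,4-trimethyl-8-(4-methylpent-3-en-1-yl)-11-(propan-2-yl)spiro[5.5]undec-8-ene-1,5-dione F5. This ketal can lose methanol only towards C2, because C4 is quaternary, and so gives 19. Any enol ether at C1 is returned to the same equilibrium.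

Step 3. Hydrozirconation may discriminate poorly between the two terminal double bonds of the diene, and acylation by the hindered acid chloride may be slow. The fallback sets out from 4 and 5 and comes back at 8.
- Disiamylborane hydroborates only the monosubstituted double bond of 5, and H2O2/NaOH gives 7-methyl-3-methylideneoct-6-en-1-ol F6.
- An Appel-type iodination (I2, PPh3, imidazole) gives 8-iodo-2-methyl-6-methylideneoct-2-ene F7.
- Acid 4 is coupled with MeNHOMe·HCl (carbonyldiimidazole) to (2S)-N-methoxy-N-methyl-2-(propan-2-yl)pent-4-enamide F8.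
- Iodine–lithium exchange of F7 (t-BuLi, Et2O/pentane, −78 °C) and addition to F8 (Weinreb ketone synthesis) give 8.

Further compounds
F1 | step 7 | methyl (6S)-3-(4-methylpent-3-en-1-yl)-6-(propan-2-yl)cyclohex-3-ene-1-carboxylate | COC(=O)C1CC(CCC=C(C)C)=CC[C@H]1C(C)C
F2 | step 7 | 2,2-dimethyl-3-oxopentanal | CCC(=O)C(C)(C)C=O
F3 | step 7 | methyl (6S)-1-(1-hydroxy-2,2-dimethyl-3-oxopentyl)-3-(4-methylpent-3-en-1-yl)-6-(propan-2-yl)cyclohex-3-ene-1-carboxylate, ester cis to isopropyl | COC(=O)[C@@]1(C(O)C(C)(C)C(=O)CC)CC(CCC=C(C)C)=CC[C@H]1C(C)C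
F4 | step 7 | methyl (6S)-1-(2,2-dimethyl-3-oxopentanoyl)-3-(4-methylpent-3-en-1-yl)-6-(propan-2-yl)cyclohex-3-ene-1-carboxylate, ester cis to isopropyl | COC(=O)[C@@]1(C(=O)C(C)(C)C(=O)CC)CC(CCC=C(C)C)=CC[C@H]1C(C)C
F5 | step 8 | (6R,11S)-3,3-dimethoxy-2,4,4-trimethyl-8-(4-methylpent-3-en-1-yl)-11-(propan-2-yl)spiro[5.5]undec-8-ene-1,5-dione | COC1(OC)C(C)C(=O)[C@]2(CC(CCC=C(C)C)=CC[C@H]2C(C)C)C(=O)C1(C)C
F6 | step 3 | 7-methyl-3-methylideneoct-6-en-1-ol | CC(C)=CCCC(=C)CCO
F7 | step 3 | 8-iodo-2-methyl-6-methylideneoct-2-ene | CC(C)=CCCC(=C)CCI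
F8 | step 3 | (2S)-N-methoxy-N-methyl-2-(propan-2-yl)pent-4-enamide | C=CC[C@@H](C(C)C)C(=O)N(C)OC
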